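**Plan**

1. Tetralin numbering is used. C1 is the diaryl methine. C2 and C3 carry the hydroxymethyl carbons C9' and C9. C4 is the benzylic CH2. Ring A is C4a–C8a with 6-OMe, 7-OH and 8-OH. The target is (1S,2R,3S), that is 1,2-trans and 2,3-cis.
2. Cuts in retrosynthetic order: the O7 benzyl group; the cis-1,4-diol folded back into a cis-fused γ-lactone (ring C, C9'=O on C2, O–C9 on C3); C1–C2 (ring B); C8a–C1, which releases 3,4,5-trimethoxybenzaldehyde; and the lactone, which goes back through a Stobbe half-ester to 5-hydroxyvanillin and dimethyl succinate.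
3. Enabling feature: the free 8-OH of ring A is ortho to C8a, so O8–C8–C8a–C1 is a latent o-quinone methide with C1 as acceptor, helped by the 6-OMe para to C8a. The α-carbon of ring C is C2, the donor.
4. The same 8-OH first directs the C8a–C1 bond through a boron template. It then stores the unit as a temporary 1,3,2-dioxaborin ring that masks both oxygens until the closure.
5. Forward order: side chain on ring A, ring C, the temporary dioxaborin ring, ring B last, then lactone reduction and debenzylation.
6. Stereochemistry: C3 comes from a rhodium-catalysed asymmetric hydrogenation. C2 and C1 both derive from C3 in the ring closure, with the cis fusion enforced by ring C and the 1,2-trans relation set by the o-quinone methide geometry. The usual C1–C8a closure followed by epimerisation cannot give this array.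

Key step: step 6

Assumption: the (R,R)-ligand is taken to give the (S)-configured hydrogenation product, in line with the sense known for β-aryl itaconate half-esters. If the sense proves opposite, the (S,S)-ligand is used and nothing else changes.

**Step 1**
Reactants: 1 3,4-dihydroxy-5-methoxybenzaldehyde (5-hydroxyvanillin); 2 benzyl bromide
Product: 3 4-(benzyloxy)-3-hydroxy-5-methoxybenzaldehyde
Conditions: BnBr (1.05 equiv), NaHCO3 (1.5 equiv), DMF, 40 °C
Reagents that add atoms: benzyl bromide (2), BrCc1ccccc1
Why: Williamson ether synthesis under pKa control: the 4-OH, para to the formyl group, is much the more acidic phenol, so the weak base ionises only this one and the benzyl group should go on O4 (the later O7), which leaves the 3-OH (the later O8) free.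

**Step 2**
Reactants: 3 4-(benzyloxy)-3-hydroxy-5-methoxybenzaldehyde; 4 dimethyl succinate
Product: 5 (E)-4-[4-(benzyloxy)-3-hydroxy-5-methoxyphenyl]-3-(methoxycarbonyl)but-3-enoic acid
Conditions: NaOMe (3 equiv), MeOH, reflux; then 2 M HCl
Reagents that add atoms: dimethyl succinate (4), COC(=O)CCC(=O)OC
Why: Stobbe condensation: the succinate enolate adds to the aldehyde, the alkoxide lactonises and the paraconic ester opens by E1cB elimination to the (E)-half-ester, and the phenoxide formed by the extra base stands meta to the formyl group and so cannot quench it by conjugation.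

**Step 3**
Reactants: 5 (E)-half-ester
Product: 6 (3S)-4-[4-(benzyloxy)-3-hydroxy-5-methoxyphenyl]-3-(methoxycarbonyl)butanoic acid
Conditions: [Rh(cod)((R,R)-Et-DuPhos)]BF4 (1 mol %), H2 (6 bar), NaOMe (10 mol %), MeOH, rt
Reagents that add atoms: none
Why: Chelate-controlled asymmetric hydrogenation of an itaconate-type half-ester: the carboxylate and the alkene bind the cationic rhodium bisphospholane, which delivers H2 to one face and sets C3 as (S), while the aryl benzyl ether is inert to this homogeneous catalyst.

**Step 4**
Reactants: 6 (S)-half-ester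
Product: 8 (4S)-4-[4-(benzyloxy)-3-hydroxy-5-methoxybenzyl]dihydrofuran-2(3H)-one, via hydroxy acid 7 (not isolated)
Conditions: KOH (2.0 equiv), EtOH, 0 °C; CaCl2 (1.5 equiv), NaBH4 (3 equiv), EtOH, −10 °C to rt; then 3 M HCl, rt
Reagents that add atoms: none
Why: Chemoselective borohydride reduction followed by acid lactonisation: the carboxylate and phenoxide salts are inert to Ca(BH4)2, only the methyl ester is reduced, and since the KOH is used up by the two acidic protons no free base is left to epimerise C3.

**Step 5**
Reactants: 8 (S)-lactone phenol; 9 3,4,5-trimethoxybenzaldehyde; 10 phenylboronic acid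
Product: 11 (4S)-4-{[8-(benzyloxy)-7-methoxy-2-phenyl-4-(3,4,5-trimethoxyphenyl)-4H-1,3,2-benzodioxaborin-5-yl]methyl}dihydrofuran-2(3H)-one (both epimers at the dioxaborin C4, which is C1 of the target)
Conditions: 9 (1.2 equiv), PhB(OH)2 (1.2 equiv), EtCO2H (0.3 equiv), toluene, reflux, Dean–Stark trap
Reagents that add atoms: 3,4,5-trimethoxybenzaldehyde (9), COc1cc(C=O)cc(OC)c1OC; phenylboronic acid (10), OB(O)c1ccccc1
Why: Boronic acid templated ortho-specific hydroxyalkylation of a phenol: the aryl boronate half-ester binds the aldehyde and hands it over in a six-membered transition state to C8a, the only free ortho carbon (C5, para to the OH, is out of reach), and the 1,3-diol is caught as the cyclic boronate, whose C1 forms as a mixture of epimers that is of no consequence because step 6 flattens this centre.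

**Step 6**
Reactants: 11 dioxaborin lactone
Product: 14 (3aS,9S,9aR)-7-(benzyloxy)-8-hydroxy-6-methoxy-9-(3,4,5-trimethoxyphenyl)-3a,4,9,9a-tetrahydronaphtho[2,3-c]furan-1(3H)-one, via silyl ketene acetal 12 (not isolated), via o-quinone methide 13 (not isolated)
Conditions: Et3N (1.3 equiv), Me3SiOTf (1.2 equiv), CH2Cl2 (0.01 M), 0 °C; then Me3SiOTf (0.5 equiv), −78 to −20 °C; aq. NaHCO3
Reagents that add atoms: trimethylsilyl triflate, C[Si](C)(C)OS(=O)(=O)C(F)(F)F (its silyl group stands only in 12 and 13 and is lost before 14)
Why: Proposed new method: Et3N/Me3SiOTf should soft-enolise the lactone of 11 to ketene acetal 12, the extra Me3SiOTf should silylate the benzylic B–O–C1 oxygen so that the C1–O bond ionises under the push of O8 and of the para 6-OMe to the boron-capped o-quinone methide 13, C2 attacks C1, the silyl group leaves O9' again and the aqueous work-up cleaves the O8–B bond. The closest known reaction types are the Mukaiyama–Michael addition of silyl ketene acetals to o-quinone methides, the Lewis-acid reduction of 4H-1,3,2-benzodioxaborins through the same intermediate and the SN1 alkylation of silyl enol ethers with benzhydryl cations; new are the carbon nucleophile on a benzodioxaborin, the intramolecular setting and the single flask. Ring B closes in the 6-endo-trig mode at C1=C8a and in the enolexo mode at C2=C9'. C2 is controlled by C3, because the new bond must stand perpendicular to the flat dihydrofuran and the four-atom tether reaches only the face that carries C4 (torsion C1–C2–C3–C4 near 30° against near 150°), which gives the cis ring fusion, also the more stable one at this epimerisable centre. C1 is controlled by allylic strain and ring shape: the C4 methylene forces the aryl group of 13 to the O8 side (Z geometry), and in the half-chair transition state this aryl group lies pseudo-equatorial and anti to C3 while H1 points over ring C, which gives the 1,2-trans relation. The step needs C–C closure to win over O-trapping, over a p-quinone methide at C4 and over dimerisation: an O8–C9' hetero-Diels–Alder closure would demand an anti-Bredt bicyclo[3.3.1] frame with the aromatic C8a as bridgehead, the O7 benzyl ether rules out the p-quinone methide, and high dilution together with a six-membered transition state favours the ring.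

**Step 7**
Reactants: 14 cis-fused lactone
Product: 15 (1S,2R,3S)-7-(benzyloxy)-2,3-bis(hydroxymethyl)-6-methoxy-1-(3,4,5-trimethoxyphenyl)-1,2,3,4-tetrahydronaphthalen-8-ol
Conditions: LiAlH4 (3 equiv), THF, 0 °C to rt; aq. potassium sodium tartrate
Reagents that add atoms: none
Why: Hydride reduction of a lactone to the 1,4-diol: no stereocentre is involved, the cis-fused lactone is the stable C2 epimer so that basic aluminates cannot scramble it, and the phenol only consumes one hydride.

**Step 8**
Reactants: 15 benzyl-protected diol
Product: 16 target, (1S,2R,3S)-2,3-bis(hydroxymethyl)-6-methoxy-1-(3,4,5-trimethoxyphenyl)-1,2,3,4-tetrahydronaphthalene-7,8-diol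
Conditions: H2 (1 atm), Pd/C (10 wt %), degassed MeOH/EtOAc, rt
Reagents that add atoms: none
Why: Catalytic hydrogenolysis of an aryl benzyl ether: only the O–CH2Ph bond is labile, since C1 and C4 carry no heteroatom, and the neutral, oxygen-free medium suits the air-sensitive catechol.

**Compound list**

1 | 3,4-dihydroxy-5-methoxybenzaldehyde | COc1cc(C=O)cc(O)c1O | starting material
2 | benzyl bromide | BrCc1ccccc1 | starting material
3 | 4-(benzyloxy)-3-hydroxy-5-methoxybenzaldehyde | COc1cc(C=O)cc(O)c1OCc1ccccc1 | intermediate
4 | dimethyl succinate | COC(=O)CCC(=O)OC | starting material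
5 | (E)-4-[4-(benzyloxy)-3-hydroxy-5-methoxyphenyl]-3-(methoxycarbonyl)but-3-enoic acid | COC(=O)/C(CC(=O)O)=C/c1cc(O)c(OCc2ccccc2)c(OC)c1 | intermediate
6 | (3S)-4-[4-(benzyloxy)-3-hydroxy-5-methoxyphenyl]-3-(methoxycarbonyl)butanoic acid | OC(=O)C[C@@H](C(=O)OC)Cc1cc(O)c(OCc2ccccc2)c(OC)c1 | intermediate
7 | (3S)-4-[4-(benzyloxy)-3-hydroxy-5-methoxyphenyl]-3-(hydroxymethyl)butanoic acid | OC(=O)C[C@@H](CO)Cc1cc(O)c(OCc2ccccc2)c(OC)c1 | intermediate
8 | (4S)-4-[4-(benzyloxy)-3-hydroxy-5-methoxybenzyl]dihydrofuran-2(3H)-one | O=C1C[C@@H](CO1)Cc2cc(O)c(OCc3ccccc3)c(OC)c2 | intermediate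
9 | 3,4,5-trimethoxybenzaldehyde | COc1cc(C=O)cc(OC)c1OC | starting material
10 | phenylboronic acid | OB(O)c1ccccc1 | starting material
11 | (4S)-4-{[8-(benzyloxy)-7-methoxy-2-phenyl-4-(3,4,5-trimethoxyphenyl)-4H-1,3,2-benzodioxaborin-5-yl]methyl}dihydrofuran-2(3H)-one, epimer mixture at the dioxaborin C4 | COc1cc(C[C@@H]2COC(=O)C2)c2c(OB(c3ccccc3)OC2c2cc(OC)c(OC)c(OC)c2)c1OCc1ccccc1 | intermediate
12 | trimethylsilyl ketene acetal of 11: the lactone is a (3S)-5-(trimethylsilyloxy)-2,3-dihydrofuran-3-yl unit, the dioxaborin is unchanged | COc1cc(C[C@@H]2COC(O[Si](C)(C)C)=C2)c2c(OB(c3ccccc3)OC2c2cc(OC)c(OC)c(OC)c2)c1OCc1ccccc1 | intermediate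
13 | (Z)-2-(benzyloxy)-3-methoxy-6-[(3,4,5-trimethoxyphenyl)methylidene]-5-{[(3S)-5-(trimethylsilyloxy)-2,3-dihydrofuran-3-yl]methyl}cyclohexa-2,4-dien-1-one, drawn without the boron Lewis acid on O8 | O=C1C(OCc2ccccc2)=C(OC)C=C(C[C@@H]2COC(O[Si](C)(C)C)=C2)/C1=C/c1cc(OC)c(OC)c(OC)c1 | intermediate
14 | (3aS,9S,9aR)-7-(benzyloxy)-8-hydroxy-6-methoxy-9-(3,4,5-trimethoxyphenyl)-3a,4,9,9a-tetrahydronaphtho[2,3-c]furan-1(3H)-one | COc1cc2c(c(O)c1OCc1ccccc1)[C@H](c1cc(OC)c(OC)c(OC)c1)[C@@H](C(=O)O3)[C@@H](C3)C2 | intermediate
15 | (1S,2R,3S)-7-(benzyloxy)-2,3-bis(hydroxymethyl)-6-methoxy-1-(3,4,5-trimethoxyphenyl)-1,2,3,4-tetrahydronaphthalen-8-ol | COc1cc2c(c(O)c1OCc1ccccc1)[C@H](c1cc(OC)c(OC)c(OC)c1)[C@@H](CO)[C@@H](CO)C2 | intermediate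
16 | (1S,2R,3S)-2,3-bis(hydroxymethyl)-6-methoxy-1-(3,4,5-trimethoxyphenyl)-1,2,3,4-tetrahydronaphthalene-7,8-diol, also named (6S,7R,8S)-6,7-bis(hydroxymethyl)-3-methoxy-8-(3,4,5-trimethoxyphenyl)-5,6,7,8-tetrahydronaphthalene-1,2-diol | COc1cc2c(c(O)c1O)[C@H](c1cc(OC)c(OC)c(OC)c1)[C@@H](CO)[C@@H](CO)C2 | target

Total step count: 8. Longest linear sequence: 8 steps, from 1 to 16.

**Steps most likely to fail**

**Step 6.** The dioxaborin may ionise before the lactone is enolised, so that the o-quinone methide oligomerises. The ketene acetal may be protonated back by the ammonium salt or silylated at carbon. A boat-like approach, with ring A stacked over ring C, may erode the facial selectivity at C1.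

The fallback sets out from 11 and comes back at 15. It moves the donor to the lactol oxidation level and uses only a Brønsted acid. This is a known pairing: the acid-catalysed addition of 2,3-dihydrofurans to o-quinone methides made from o-hydroxybenzhydrols.
- i-Bu2AlH (CH2Cl2, −78 °C) reduces the lactone of 11, and exchange with 1,3-propanediol removes the boron to give the benzhydrol lactol F1.
- Diphenyl phosphate (10 mol %) in wet MeCN at 40 °C should set up two equilibria, lactol to 2,3-dihydrofuran and benzhydrol to o-quinone methide.
- C1–C2 should then close on the same five-membered template to the cyclised lactol F2, with water recapturing the oxocarbenium ion at C9'.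
- NaBH4 in MeOH reduces F2 to 15.

**Step 5.** Carbon–carbon bond formation at the crowded C8a, flanked by O8 and the C4 methylene, may be slow. The electron-rich product may also ionise thermally and arylate a second phenol.

The fallback sets out from 8 and comes back at 11. It splits the event into two known reactions.
- Casnati–Skattebøl ortho-formylation (MgCl2, Et3N, paraformaldehyde, MeCN, reflux) puts the smallest possible electrophile on C8a and gives the salicylaldehyde F3.
- 3,4,5-Trimethoxyphenylmagnesium bromide (2.1 equiv, THF, −78 °C) adds to the chelated aldehyde faster than to the lactone and gives the o-hydroxybenzhydrol lactone F4.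
- PhB(OH)2 in toluene with azeotropic removal of water closes F4 to 11.

**Step 2.** Addition to the phenoxide-bearing aldehyde may be sluggish, so that self-condensation of the succinate takes over.

The fallback sets out from 3 and comes back at 5. It replaces the basic condensation by a neutral Wittig olefination.
- Dimethyl 2-(triphenylphosphoranylidene)succinate (toluene, reflux) gives the benzylidene succinate diester F5.
- LiOH (2 equiv, THF/H2O, 0 °C) hydrolyses only the unconjugated, less hindered ester to give 5.

**Further compounds**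

F1 | step 6 | (4S)-4-{4-(benzyloxy)-3-hydroxy-2-[hydroxy(3,4,5-trimethoxyphenyl)methyl]-5-methoxybenzyl}tetrahydrofuran-2-ol, mixture at the carbinol and anomeric carbons | COc1cc(C[C@@H]2COC(O)C2)c(C(O)c2cc(OC)c(OC)c(OC)c2)c(O)c1OCc1ccccc1
F2 | step 6 | (3aS,9S,9aR)-7-(benzyloxy)-6-methoxy-9-(3,4,5-trimethoxyphenyl)-1,3,3a,4,9,9a-hexahydronaphtho[2,3-c]furan-1,8-diol, anomer mixture | COc1cc2c(c(O)c1OCc1ccccc1)[C@H](c1cc(OC)c(OC)c(OC)c1)[C@@H](C(O)O3)[C@@H](C3)C2
F3 | step 5 | 3-(benzyloxy)-2-hydroxy-4-methoxy-6-{[(3S)-5-oxotetrahydrofuran-3-yl]methyl}benzaldehyde | COc1cc(C[C@@H]2COC(=O)C2)c(C=O)c(O)c1OCc1ccccc1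
F4 | step 5 | (4S)-4-{4-(benzyloxy)-3-hydroxy-2-[hydroxy(3,4,5-trimethoxyphenyl)methyl]-5-methoxybenzyl}dihydrofuran-2(3H)-one, mixture at the carbinol carbon | COc1cc(C[C@@H]2COC(=O)C2)c(C(O)c2cc(OC)c(OC)c(OC)c2)c(O)c1OCc1ccccc1
F5 | step 2 | dimethyl (E)-2-[4-(benzyloxy)-3-hydroxy-5-methoxybenzylidene]succinate | COC(=O)/C(CC(=O)OC)=C/c1cc(O)c(OCc2ccccc2)c(OC)c1
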